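**Strategy.** The congested ether between ring A C1 and ring B is not made by arylation; ring A is instead grown on the ring B oxygen. Ring A is a 1,3,5-triol whose ether carbon C1 lies between the hydroxylated C2 and C6, the oxygenation pattern of a triketide with the ether oxygen on its terminal carbon. A methyl 6-aryloxy-3,5-dioxohexanoate (9), whose O–CH2 bond comes from a simple phenol alkylation, is folded by an intramolecular Claisen acylation (C6 onto the ester carbon) that closes ring A and aromatises in one operation. Rings C to G are added by aryl ether couplings alternating with Dakin-type oxidations, one convergent Ullmann union and a final global demethylation.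

Key step: step 5

Assumption: 2-fluoro-4,6-dimethoxybenzaldehyde (21) and 4-fluoro-2,6-dimethoxybenzaldehyde (25) are taken as purchasable; each is otherwise one formylation away from 1-fluoro-3,5-dimethoxybenzene.

Remark: the target and all intermediates are achiral, so no stereocentre has to be set.

**Route**

Step 1
Reactants: 1 syringaldehyde
Product: 2 4-(benzyloxy)-3,5-dimethoxybenzaldehyde
Conditions: BnBr, K2CO3, DMF, 60 °C
Reagents that add atoms: benzyl bromide, BrCc1ccccc1
Why: Williamson etherification (SN2 at a benzylic bromide) masks the ring B C4 oxygen with a group that later leaves by hydrogenolysis without touching methyl ethers.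

Step 2
Reactants: 2 4-(benzyloxy)-3,5-dimethoxybenzaldehyde
Product: 4 4-(benzyloxy)-3,5-dimethoxyphenol, via aryl formate 3 (not isolated)
Conditions: mCPBA, CH2Cl2, 0 °C to rt; then Et3N (cat.), MeOH, rt
Reagents that add atoms: mCPBA (3-chloroperoxybenzoic acid), OOC(=O)c1cccc(Cl)c1
Why: Baeyer–Villiger oxidation in its Dakin-type form, in which the electron-rich aryl group migrates to oxygen and formate 3 is cleaved by base-catalysed methanolysis, the benzyl and methyl ethers being inert to the peracid.

Step 3
Reactants: 4 4-(benzyloxy)-3,5-dimethoxyphenol; 5 methyl bromoacetate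
Product: 6 methyl 2-[4-(benzyloxy)-3,5-dimethoxyphenoxy]acetate
Conditions: K2CO3, acetone, reflux
Reagents that add atoms: none
Why: Williamson alkylation (SN2) of the unhindered ring B phenoxide at a primary α-bromo ester lays down, as an ordinary O–CH2 bond, the ether that becomes the hindered ring A C1–O linkage.

Step 4
Reactants: 6 methyl 2-[4-(benzyloxy)-3,5-dimethoxyphenoxy]acetate; 7 methyl acetoacetate
Product: 9 methyl 6-[4-(benzyloxy)-3,5-dimethoxyphenoxy]-3,5-dioxohexanoate, via methyl acetoacetate dianion 8 (not isolated)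
Conditions: 7 (2.5 equiv), LiN(iPr)2 (commercial solution, 5 equiv), THF, 0 °C; then 6, −78 to 0 °C; aq. HCl
Reagents that add atoms: none
Why: Claisen-type γ-acylation of dianion 8 by the activated α-aryloxy ester occurs at the more nucleophilic terminal carbanion, the excess of 8 covering deprotonation of the more acidic product, and the methyl ester is kept so that the later cyclisation runs with matching methoxide.

Step 5
Reactants: 9 methyl 6-[4-(benzyloxy)-3,5-dimethoxyphenoxy]-3,5-dioxohexanoate
Product: 11 2-[4-(benzyloxy)-3,5-dimethoxyphenoxy]benzene-1,3,5-triol, via 2-aryloxycyclohexane-1,3,5-trione 10 (not isolated)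
Conditions: Mg(OMe)2 (3 equiv), MeOH, 90 °C (sealed tube), under argon; then 1 M HCl, 0 °C
Reagents that add atoms: none
Why: Mg(OMe)2 turns 9 into its chelated polyenolate, and the C6 enolate carbon, made acidic by the C5 carbonyl and the aryloxy oxygen, adds to the magnesium-bound ester carbonyl C1; loss of methoxide gives trione 10, which enolises to the aromatic triol. The closest known reaction type is the Claisen-mode cyclisation of poly-β-keto esters to phloroglucinols, as in the Mg(OMe)2-mediated closure of 3,5,7-trioxo esters and the base-induced closure of methyl 3,5-dioxohexanoate. Ring A closes in a 6-(enolendo)-exo-trig mode, the new bond being ring A C1–C2. No stereocentre is formed. The selectivity required is C-acylation at C6 over O-acylation by the C5 enolate oxygen (lactonisation to a 4-hydroxy-2-pyrone), and it is secured because methoxide is both base and leaving group, so the lactone is reopened to the open-chain chelate by the same reagent while the carbocycle is drained irreversibly as the aromatic phenoxide. An aldol closure is impossible in a triketide of this length, so no third pathway competes.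

Step 6
Reactants: 11 2-[4-(benzyloxy)-3,5-dimethoxyphenoxy]benzene-1,3,5-triol
Product: 12 2-[4-(benzyloxy)-3,5-dimethoxyphenoxy]-1,3,5-trimethoxybenzene
Conditions: Me2SO4, K2CO3, acetone, reflux, under argon
Reagents that add atoms: dimethyl sulfate, COS(=O)(=O)OC
Why: Williamson O-methylation with the hard electrophile dimethyl sulfate in acetone favours O- over C-alkylation of phloroglucinols and converts the three air-sensitive hydroxyls into robust methyl ethers.

Step 7
Reactants: 12 2-[4-(benzyloxy)-3,5-dimethoxyphenoxy]-1,3,5-trimethoxybenzene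
Product: 13 2,6-dimethoxy-4-(2,4,6-trimethoxyphenoxy)phenol
Conditions: H2 (1 atm), Pd/C (10 wt% Pd on carbon), EtOAc–MeOH, rt
Reagents that add atoms: none
Why: Catalytic hydrogenolysis of the benzyl aryl ether frees only the ring B C4 hydroxyl, since diaryl and methyl aryl ethers are stable to these conditions.

Step 8
Reactants: 14 5-bromo-1,2,3-trimethoxybenzene
Product: 16 6-bromo-2,3,4-trimethoxybenzaldehyde, via aryl chloro(methoxy)methane 15 (not isolated)
Conditions: Cl2CHOMe, TiCl4, CH2Cl2, −10 to 0 °C; then ice water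
Reagents that add atoms: dichloromethyl methyl ether, COC(Cl)Cl; water, O
Why: Rieche formylation (electrophilic aromatic substitution) can only occur at the two equivalent free positions of 14, each ortho and para to methoxy groups, so the regiochemistry is unambiguous, and hydrolysis of 15 on work-up releases the aldehyde.

Step 9
Reactants: 13 2,6-dimethoxy-4-(2,4,6-trimethoxyphenoxy)phenol; 16 6-bromo-2,3,4-trimethoxybenzaldehyde
Product: 17 6-[2,6-dimethoxy-4-(2,4,6-trimethoxyphenoxy)phenoxy]-2,3,4-trimethoxybenzaldehyde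
Conditions: CuI (10 mol%), picolinic acid (20 mol%), K3PO4, DMSO, 90 °C, under argon
Reagents that add atoms: none
Why: Copper-catalysed Ullmann diaryl ether synthesis in which the ortho-formyl group activates the C–Br bond and the picolinic acid ligand accommodates the doubly ortho-substituted phenoxide of 13, forming the ring B–ring C ether.

Step 10
Reactants: 17 6-[2,6-dimethoxy-4-(2,4,6-trimethoxyphenoxy)phenoxy]-2,3,4-trimethoxybenzaldehyde
Product: 19 6-[2,6-dimethoxy-4-(2,4,6-trimethoxyphenoxy)phenoxy]-2,3,4-trimethoxyphenol, via aryl formate 18 (not isolated)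
Conditions: mCPBA (1.2 equiv), CH2Cl2, 0 °C; then Et3N (cat.), MeOH, rt
Reagents that add atoms: mCPBA (3-chloroperoxybenzoic acid), OOC(=O)c1cccc(Cl)c1
Why: Baeyer–Villiger oxidation (Dakin-type) of the doubly ortho-oxygenated aldehyde with aryl migration, then methanolysis of formate 18, turns the activating formyl group into the ring C C6 hydroxyl needed for the next ether.

Step 11
Reactants: 20 4-bromo-2,6-dimethoxyphenol; 21 2-fluoro-4,6-dimethoxybenzaldehyde
Product: 22 2-(4-bromo-2,6-dimethoxyphenoxy)-4,6-dimethoxybenzaldehyde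
Conditions: Cs2CO3, DMSO, 110 °C
Reagents that add atoms: none
Why: Nucleophilic aromatic substitution (addition–elimination through a Meisenheimer adduct) of the fluoride ortho to the formyl group by the phenoxide of 20 forms the ring D–ring E ether, and without copper the aryl bromide is untouched.

Step 12
Reactants: 22 2-(4-bromo-2,6-dimethoxyphenoxy)-4,6-dimethoxybenzaldehyde
Product: 24 2-(4-bromo-2,6-dimethoxyphenoxy)-4,6-dimethoxyphenol, via aryl formate 23 (not isolated)
Conditions: mCPBA (1.2 equiv), CH2Cl2, 0 °C to rt; then Et3N (cat.), MeOH, rt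
Reagents that add atoms: mCPBA (3-chloroperoxybenzoic acid), OOC(=O)c1cccc(Cl)c1
Why: Baeyer–Villiger oxidation (Dakin-type) with migration of the electron-rich aryl group and methanolysis of formate 23 gives the ring E C6 hydroxyl, the aryl bromide being inert to peracid.

Step 13
Reactants: 24 2-(4-bromo-2,6-dimethoxyphenoxy)-4,6-dimethoxyphenol; 25 4-fluoro-2,6-dimethoxybenzaldehyde
Product: 26 4-[2-(4-bromo-2,6-dimethoxyphenoxy)-4,6-dimethoxyphenoxy]-2,6-dimethoxybenzaldehyde
Conditions: Cs2CO3, DMSO, 110 °C
Reagents that add atoms: none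
Why: Nucleophilic aromatic substitution at the unhindered fluoride para to the formyl group by the hindered ring E phenoxide forms the ring E–ring F ether, again without copper, so the ring D bromide survives.

Step 14
Reactants: 26 4-[2-(4-bromo-2,6-dimethoxyphenoxy)-4,6-dimethoxyphenoxy]-2,6-dimethoxybenzaldehyde
Product: 28 4-[2-(4-bromo-2,6-dimethoxyphenoxy)-4,6-dimethoxyphenoxy]-2,6-dimethoxyphenol, via aryl formate 27 (not isolated)
Conditions: mCPBA (1.2 equiv), CH2Cl2, 0 °C to rt; then Et3N (cat.), MeOH, rt
Reagents that add atoms: mCPBA (3-chloroperoxybenzoic acid), OOC(=O)c1cccc(Cl)c1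
Why: Baeyer–Villiger oxidation (Dakin-type) of the 2,6-dimethoxybenzaldehyde and methanolysis of formate 27 unveil the ring F C4 hydroxyl, which stays protected as the formate until the peracid is consumed.

Step 15
Reactants: 28 4-[2-(4-bromo-2,6-dimethoxyphenoxy)-4,6-dimethoxyphenoxy]-2,6-dimethoxyphenol; 29 5-iodo-1,2,3-trimethoxybenzene
Product: 30 5-bromo-2-{2-[3,5-dimethoxy-4-(3,4,5-trimethoxyphenoxy)phenoxy]-3,5-dimethoxyphenoxy}-1,3-dimethoxybenzene
Conditions: 29 (3 equiv), CuI (10 mol%), picolinic acid (20 mol%), K3PO4, DMSO, 80 °C, under argon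
Reagents that add atoms: none
Why: Copper-catalysed Ullmann etherification that is chemoselective for the more reactive aryl iodide, used in excess, over the ring D bromide, attaching ring G to the hindered ring F phenoxide.

Step 16
Reactants: 19 6-[2,6-dimethoxy-4-(2,4,6-trimethoxyphenoxy)phenoxy]-2,3,4-trimethoxyphenol; 30 5-bromo-2-{2-[3,5-dimethoxy-4-(3,4,5-trimethoxyphenoxy)phenoxy]-3,5-dimethoxyphenoxy}-1,3-dimethoxybenzene
Product: 31 heptadecamethyl ether of the target (rings A to G joined as in the target, all seventeen hydroxyls as methoxy groups)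
Conditions: CuI (20 mol%), picolinic acid (40 mol%), K3PO4, DMSO, 110 °C, under argon
Reagents that add atoms: none
Why: Copper-catalysed Ullmann diaryl ether synthesis between the hindered ring C phenoxide and an aryl bromide with no ortho substituent, the arrangement in which ligand-accelerated couplings tolerate a doubly ortho-substituted phenol.

Step 17
Reactants: 31 heptadecamethyl ether of the target
Product: 32 CNP0351377.0
Conditions: BBr3 (ca. 2 equiv per OMe), CH2Cl2, −78 °C to rt, under argon; then H2O, 0 °C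
Reagents that add atoms: none
Why: Lewis-acid ether cleavage in which each methyl aryl ether is dealkylated by bromide at the methyl group through a boron-bound oxonium ion, while the six diaryl ethers, lacking an sp3 carbon on oxygen, are inert, and hydrolysis of the aryl borates should release the seventeen hydroxyls.

**Compound list**

1 | syringaldehyde (4-hydroxy-3,5-dimethoxybenzaldehyde) | COc1cc(C=O)cc(OC)c1O | starting material
2 | 4-(benzyloxy)-3,5-dimethoxybenzaldehyde | COc1cc(C=O)cc(OC)c1OCc1ccccc1 | intermediate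
3 | 4-(benzyloxy)-3,5-dimethoxyphenyl formate | COc1cc(OC=O)cc(OC)c1OCc1ccccc1 | intermediate
4 | 4-(benzyloxy)-3,5-dimethoxyphenol | COc1cc(O)cc(OC)c1OCc1ccccc1 | intermediate
5 | methyl bromoacetate | COC(=O)CBr | starting material
6 | methyl 2-[4-(benzyloxy)-3,5-dimethoxyphenoxy]acetate | COC(=O)COc1cc(OC)c(OCc2ccccc2)c(OC)c1 | intermediate
7 | methyl acetoacetate | COC(=O)CC(C)=O | starting material
8 | dilithium dianion of methyl acetoacetate (dilithium 1-methoxybuta-1,3-diene-1,3-diolate) | [Li+].[Li+].C=C([O-])C=C([O-])OC | intermediate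
9 | methyl 6-[4-(benzyloxy)-3,5-dimethoxyphenoxy]-3,5-dioxohexanoate | COC(=O)CC(=O)CC(=O)COc1cc(OC)c(OCc2ccccc2)c(OC)c1 | intermediate
10 | 2-[4-(benzyloxy)-3,5-dimethoxyphenoxy]cyclohexane-1,3,5-trione | O=C1CC(=O)C(Oc2cc(OC)c(OCc3ccccc3)c(OC)c2)C(=O)C1 | intermediate
11 | 2-[4-(benzyloxy)-3,5-dimethoxyphenoxy]benzene-1,3,5-triol | Oc1cc(O)c(Oc2cc(OC)c(OCc3ccccc3)c(OC)c2)c(O)c1 | intermediate
12 | 2-[4-(benzyloxy)-3,5-dimethoxyphenoxy]-1,3,5-trimethoxybenzene | COc1cc(OC)c(Oc2cc(OC)c(OCc3ccccc3)c(OC)c2)c(OC)c1 | intermediate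
13 | 2,6-dimethoxy-4-(2,4,6-trimethoxyphenoxy)phenol | COc1cc(OC)c(Oc2cc(OC)c(O)c(OC)c2)c(OC)c1 | intermediate
14 | 5-bromo-1,2,3-trimethoxybenzene | COc1cc(Br)cc(OC)c1OC | starting material
15 | 1-bromo-2-[chloro(methoxy)methyl]-3,4,5-trimethoxybenzene | COC(Cl)c1c(Br)cc(OC)c(OC)c1OC | intermediate
16 | 6-bromo-2,3,4-trimethoxybenzaldehyde | O=Cc1c(Br)cc(OC)c(OC)c1OC | intermediate
17 | 6-[2,6-dimethoxy-4-(2,4,6-trimethoxyphenoxy)phenoxy]-2,3,4-trimethoxybenzaldehyde | O=Cc1c(Oc2c(OC)cc(Oc3c(OC)cc(OC)cc3OC)cc2OC)cc(OC)c(OC)c1OC | intermediate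
18 | 6-[2,6-dimethoxy-4-(2,4,6-trimethoxyphenoxy)phenoxy]-2,3,4-trimethoxyphenyl formate | O=COc1c(Oc2c(OC)cc(Oc3c(OC)cc(OC)cc3OC)cc2OC)cc(OC)c(OC)c1OC | intermediate
19 | 6-[2,6-dimethoxy-4-(2,4,6-trimethoxyphenoxy)phenoxy]-2,3,4-trimethoxyphenol | Oc1c(Oc2c(OC)cc(Oc3c(OC)cc(OC)cc3OC)cc2OC)cc(OC)c(OC)c1OC | intermediate
20 | 4-bromo-2,6-dimethoxyphenol | COc1cc(Br)cc(OC)c1O | starting material
21 | 2-fluoro-4,6-dimethoxybenzaldehyde | COc1cc(F)c(C=O)c(OC)c1 | starting material
22 | 2-(4-bromo-2,6-dimethoxyphenoxy)-4,6-dimethoxybenzaldehyde | COc1cc(Oc2c(OC)cc(Br)cc2OC)c(C=O)c(OC)c1 | intermediate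
23 | 2-(4-bromo-2,6-dimethoxyphenoxy)-4,6-dimethoxyphenyl formate | COc1cc(Oc2c(OC)cc(Br)cc2OC)c(OC=O)c(OC)c1 | intermediate
24 | 2-(4-bromo-2,6-dimethoxyphenoxy)-4,6-dimethoxyphenol | COc1cc(Oc2c(OC)cc(Br)cc2OC)c(O)c(OC)c1 | intermediate
25 | 4-fluoro-2,6-dimethoxybenzaldehyde | COc1cc(F)cc(OC)c1C=O | starting material
26 | 4-[2-(4-bromo-2,6-dimethoxyphenoxy)-4,6-dimethoxyphenoxy]-2,6-dimethoxybenzaldehyde | COc1cc(Oc2c(OC)cc(OC)cc2Oc2c(OC)cc(Br)cc2OC)cc(OC)c1C=O | intermediate
27 | 4-[2-(4-bromo-2,6-dimethoxyphenoxy)-4,6-dimethoxyphenoxy]-2,6-dimethoxyphenyl formate | COc1cc(Oc2c(OC)cc(OC)cc2Oc2c(OC)cc(Br)cc2OC)cc(OC)c1OC=O | intermediate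
28 | 4-[2-(4-bromo-2,6-dimethoxyphenoxy)-4,6-dimethoxyphenoxy]-2,6-dimethoxyphenol | COc1cc(Oc2c(OC)cc(OC)cc2Oc2c(OC)cc(Br)cc2OC)cc(OC)c1O | intermediate
29 | 5-iodo-1,2,3-trimethoxybenzene | COc1cc(I)cc(OC)c1OC | starting material
30 | 5-bromo-2-{2-[3,5-dimethoxy-4-(3,4,5-trimethoxyphenoxy)phenoxy]-3,5-dimethoxyphenoxy}-1,3-dimethoxybenzene | COc1cc(Oc2c(OC)cc(Oc3c(OC)cc(OC)cc3Oc3c(OC)cc(Br)cc3OC)cc2OC)cc(OC)c1OC | intermediate
31 | heptadecamethyl ether of the target: ring A 2,4,6-trimethoxyphenyl; rings B, D and F 3,5-dimethoxy-1,4-phenylenedioxy; ring C 3,4,5-trimethoxy-1,2-phenylenedioxy; ring E 3,5-dimethoxy-1,2-phenylenedioxy; ring G 3,4,5-trimethoxyphenyl | COc1cc(OC)c(Oc2cc(OC)c(Oc3cc(OC)c(OC)c(OC)c3Oc3cc(OC)c(Oc4cc(OC)cc(OC)c4Oc4cc(OC)c(Oc5cc(OC)c(OC)c(OC)c5)c(OC)c4)c(OC)c3)c(OC)c2)c(OC)c1 | intermediate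
32 | CNP0351377.0, the seven-ring polyaryl ether with seventeen free hydroxyls (rings A to G as in 31, OH in place of OMe) | Oc1cc(O)c(Oc2cc(O)c(Oc3cc(O)c(O)c(O)c3Oc3cc(O)c(Oc4cc(O)cc(O)c4Oc4cc(O)c(Oc5cc(O)c(O)c(O)c5)c(O)c4)c(O)c3)c(O)c2)c(O)c1 | target

**Step count and risk**

Total steps: 17. Longest linear sequence: 11 steps (steps 1 to 7, 9, 10, 16, 17).

Steps most likely to fail:

1. Step 5. The chain may stall as an unreactive magnesium diketonate because C6 is its least acidic carbon, lactonise through the C5 enolate oxygen, or fragment by retro-Claisen cleavage on forcing. Fallback: abandon the fold and make the ring A–ring B ether by arylation from the hindered phenol side. Setting out from 20, O-benzylation (BnBr, K2CO3, DMF) should give 2-(benzyloxy)-5-bromo-1,3-dimethoxybenzene F1. Ullmann coupling of F1 with commercial 2,4,6-trimethoxyphenol (CuI, picolinic acid, K3PO4, DMSO, 100 °C) should then deliver 12, where the route is rejoined before step 7.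

2. Step 16. C–O bond formation at the doubly ortho-substituted ring C phenoxide may be too slow, so that protodebromination of the bromide and oxidative degradation of the electron-rich phenol take over. Fallback: reverse the role of the ring D partner. Setting out from 30, bromine–lithium exchange (n-BuLi, THF, −78 °C), trapping with B(OiPr)3 and acidic work-up should give (4-{2-[3,5-dimethoxy-4-(3,4,5-trimethoxyphenoxy)phenoxy]-3,5-dimethoxyphenoxy}-3,5-dimethoxyphenyl)boronic acid F2. Chan–Lam–Evans oxidative coupling of F2 with 19 (Cu(OAc)2, pyridine, 4 Å molecular sieves, CH2Cl2, dry air, rt) should return to the route at 31.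

3. Step 17. Cleavage of some of the seventeen methyl ethers may remain incomplete, and the free polyphenol may oxidise in air during chromatographic purification. Fallback: exchange the protecting groups in a telescoped operation so that purification is done on a stable derivative. Setting out from 31, the crude product of the BBr3 treatment is not purified but acetylated at once (Ac2O, pyridine, DMAP, under argon) to the heptadecaacetate of the target F3, which is purified on silica. Acid-catalysed methanolysis of F3 (HCl generated from AcCl in MeOH, under argon) should then release 32.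

**Further compounds**

F1 | step 5 | 2-(benzyloxy)-5-bromo-1,3-dimethoxybenzene | COc1cc(Br)cc(OC)c1OCc1ccccc1
F2 | step 16 | (4-{2-[3,5-dimethoxy-4-(3,4,5-trimethoxyphenoxy)phenoxy]-3,5-dimethoxyphenoxy}-3,5-dimethoxyphenyl)boronic acid | COc1cc(Oc2c(OC)cc(Oc3c(OC)cc(OC)cc3Oc3c(OC)cc(B(O)O)cc3OC)cc2OC)cc(OC)c1OC
F3 | step 17 | heptadecaacetate of the target (all seventeen hydroxyls as acetates) | CC(=O)Oc1cc(OC(C)=O)c(Oc2cc(OC(C)=O)c(Oc3cc(OC(C)=O)c(OC(C)=O)c(OC(C)=O)c3Oc3cc(OC(C)=O)c(Oc4cc(OC(C)=O)cc(OC(C)=O)c4Oc4cc(OC(C)=O)c(Oc5cc(OC(C)=O)c(OC(C)=O)c(OC(C)=O)c5)c(OC(C)=O)c4)c(OC(C)=O)c3)c(OC(C)=O)c2)c(OC(C)=O)c1
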